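**Plan**

1. Retrosynthetic cuts: the biaryl C–C bond (Suzuki–Miyaura) gives lignan boronate 19 and bromo-dihydroflavonol 27. In 27 the O1–C2 bond (epoxide opening) and the Cα=Cβ bond (Claisen–Schmidt) are cut. In the lignan the lactol-level C–O bond of the bromoaryl ring and the C2–C3 bond of the guaiacyl tetrahydrofuran are cut.
2. Enabling feature: in the guaiacyl tetrahydrofuran (O1, C2–aryl, C3, C4, C5H2) the benzylic C2 lies between the ring oxygen and C3, and C3 carries the carbon that ends as the CH2–O of the second ring. C2 can therefore be an acetal carbon and C3 with that carbon an enol ether, tied together in a seven-membered 2-aryl-4,5-dihydro-1,3-dioxepine (13).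
3. Key event: a silyl triflate opens the acetal of 13 at the enol oxygen and the enol carbon closes onto the oxocarbenium ion. This 7 → 5 ring contraction (1,3 O-to-C shift) makes the C2–C3 bond and unmasks an aldehyde. After C3 epimerization the side-chain benzylic hydroxyl captures it as the lactol of the second ring.
4. Forward order: Evans aldol (side chain), mixed vinyl acetal and ring-closing metathesis (dioxepine), ring contraction (guaiacyl tetrahydrofuran), lactol formation and reduction (second tetrahydrofuran), borylation; chromanone by chalcone epoxidation and cyclization; biaryl coupling; debenzylation.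
5. Stereochemistry: the two side-chain centres come from the oxazolidinone auxiliary (syn-aldol). C2 and C3 of the tetrahydrofuran are relayed from the dioxepine C5 in the contraction and the lactol funnel. C2/C3 of the chromanone come from the poly-L-leucine epoxidation (C3 retained, C2 inverted on closure).

Key step: step 10

Remark: the target is read as (+)-pinoresinol joined through C5 of one guaiacyl ring to C5' of ring B of (2R,3R)-dihydroquercetin; compounds 1, 3, 8, 20 and 22 are taken as commercial, and all phenols are carried as benzyl ethers.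

**Route**

Step 1
Reactants: 1 3-bromo-4-hydroxy-5-methoxybenzaldehyde (5-bromovanillin)
Product: 2 4-(benzyloxy)-3-bromo-5-methoxybenzaldehyde
Conditions: BnBr, K2CO3, DMF, 60 °C
Reagents that add atoms: benzyl bromide, BrCc1ccccc1
Why: Williamson etherification of the phenoxide should proceed cleanly despite the two ortho substituents because benzyl bromide is an unhindered SN2 electrophile.

Step 2
Reactants: 3 (S)-4-benzyloxazolidin-2-one
Product: 4 (S)-4-benzyl-3-[(E)-but-2-enoyl]oxazolidin-2-one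
Conditions: n-BuLi, THF, −78 °C; then (E)-but-2-enoyl chloride, −78 → 0 °C
Reagents that add atoms: (E)-but-2-enoyl chloride, C/C=C/C(Cl)=O
Why: N-acylation of the lithiated oxazolidinone with an acid chloride is the standard preparation of Evans imides and leaves the auxiliary stereocentre untouched.

Step 3
Reactants: 4 (S)-4-benzyl-3-[(E)-but-2-enoyl]oxazolidin-2-one; 2 4-(benzyloxy)-3-bromo-5-methoxybenzaldehyde
Product: 5 (S)-4-benzyl-3-{(2S)-2-[(S)-[4-(benzyloxy)-3-bromo-5-methoxyphenyl](hydroxy)methyl]but-3-enoyl}oxazolidin-2-one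
Conditions: Bu2BOTf, Et3N, CH2Cl2, −78 → 0 °C; then 2, −78 → 0 °C; H2O2, MeOH, pH 7 buffer work-up
Reagents that add atoms: none
Why: Evans syn-aldol reaction in which the Z boron dienolate of the crotonyl imide reacts at its α-carbon through a Zimmerman–Traxler chair, the benzyl group of the auxiliary shielding one enolate face, so that the vinyl-bearing carbon (S) and the carbinol carbon (S) should both be set.

Step 4
Reactants: 5 aldol adduct
Product: 6 (S)-4-benzyl-3-{(2S)-2-[(S)-[4-(benzyloxy)-3-bromo-5-methoxyphenyl][(tert-butyldimethylsilyl)oxy]methyl]but-3-enoyl}oxazolidin-2-one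
Conditions: TBSOTf, 2,6-lutidine, CH2Cl2, 0 °C
Reagents that add atoms: tert-butyldimethylsilyl triflate, CC(C)(C)[Si](C)(C)OS(=O)(=O)C(F)(F)F
Why: Silylation of the secondary benzylic alcohol with the silyl triflate and a hindered base is fast at low temperature and blocks retro-aldol cleavage and later acetal formation at this oxygen.

Step 5
Reactants: 6 silyl ether of the aldol adduct
Product: 7 (2R)-2-{(S)-[4-(benzyloxy)-3-bromo-5-methoxyphenyl][(tert-butyldimethylsilyl)oxy]methyl}but-3-en-1-ol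
Conditions: LiBH4, MeOH (1 equiv), THF, 0 °C
Reagents that add atoms: none
Why: Reductive removal of the oxazolidinone with LiBH4 should give the primary alcohol without touching the aryl bromide, the alkene or the α-stereocentre (its descriptor changes to R only through the priority change) and returns the auxiliary.

Step 6
Reactants: 8 4-(benzyloxy)-3-methoxybenzaldehyde
Product: 9 1-(benzyloxy)-4-[bis(2-bromoethoxy)methyl]-2-methoxybenzene
Conditions: 2-bromoethanol (3 equiv), p-TsOH (cat.), toluene, reflux, Dean–Stark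
Reagents that add atoms: 2-bromoethanol, OCCBr
Why: Acid-catalysed acetalization with azeotropic removal of water should convert the aryl aldehyde into the dialkyl acetal that carries the latent vinyl group.

Step 7
Reactants: 9 1-(benzyloxy)-4-[bis(2-bromoethoxy)methyl]-2-methoxybenzene; 7 (2R)-2-{(S)-[4-(benzyloxy)-3-bromo-5-methoxyphenyl][(tert-butyldimethylsilyl)oxy]methyl}but-3-en-1-ol
Product: 11 1-(benzyloxy)-4-[(2-bromoethoxy){[(2R)-2-{(S)-[4-(benzyloxy)-3-bromo-5-methoxyphenyl][(tert-butyldimethylsilyl)oxy]methyl}but-3-en-1-yl]oxy}methyl]-2-methoxybenzene (both acetal epimers), via chloro ether 10 (not isolated)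
Conditions: 9, AcCl (1.05 equiv), ZnCl2 (1 mol%), CH2Cl2, 0 °C → rt; then 7, iPr2NEt, CH2Cl2, −40 → 0 °C
Reagents that add atoms: none
Why: Acetyl chloride should convert the acetal into the α-chloro ether, which alkylates the primary alcohol under basic conditions (SN1-type substitution through the aryl-stabilized oxocarbenium ion) to give the unsymmetrical acetal irreversibly and without acid.

Step 8
Reactants: 11 mixed bromoethyl acetal
Product: 12 1-(benzyloxy)-4-[(ethenyloxy){[(2R)-2-{(S)-[4-(benzyloxy)-3-bromo-5-methoxyphenyl][(tert-butyldimethylsilyl)oxy]methyl}but-3-en-1-yl]oxy}methyl]-2-methoxybenzene (both acetal epimers)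
Conditions: KOtBu, THF, 0 °C → rt
Reagents that add atoms: none
Why: E2 dehydrobromination of a 2-bromoethyl ether with a bulky alkoxide is the usual route to vinyl ethers and the base does not reach the alkyl silyl ether, the benzyl ethers or the aryl bromide.

Step 9
Reactants: 12 mixed vinyl acetal
Product: 13 (5R)-2-[4-(benzyloxy)-3-methoxyphenyl]-5-{(S)-[4-(benzyloxy)-3-bromo-5-methoxyphenyl][(tert-butyldimethylsilyl)oxy]methyl}-4,5-dihydro-1,3-dioxepine (both C2 epimers)
Conditions: Mo(=CHCMe2Ph)(=N-2,6-iPr2C6H3)[OCMe(CF3)2]2 (10 mol%), benzene (0.01 M), 50 °C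
Reagents that add atoms: none
Why: Ring-closing metathesis between the terminal alkene and the vinyl ether, for which the molybdenum imido alkylidene is the established catalyst type, should close the seven-membered cyclic vinyl acetal with loss of ethene and without touching the C5 stereocentre.

Step 10
Reactants: 13 (5R)-2-aryl-5-substituted 4,5-dihydro-1,3-dioxepine
Product: 14 (2S,3R,4R)-2-[4-(benzyloxy)-3-methoxyphenyl]-4-{(S)-[4-(benzyloxy)-3-bromo-5-methoxyphenyl][(tert-butyldimethylsilyl)oxy]methyl}tetrahydrofuran-3-carbaldehyde (2,3-cis and 3,4-trans)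
Conditions: TMSOTf (0.2 equiv), 2,6-di-tert-butyl-4-methylpyridine (0.3 equiv), CH2Cl2, −78 °C; Et3N quench at −78 °C
Reagents that add atoms: none
Why: The silyl triflate silylates the enol oxygen O1 of the cyclic vinyl acetal and the C2–O1 bond ionizes to an (E)-oxocarbenium ion (aryl–CH=O3+) tethered to a Z silyl enol ether, whose carbon C6 attacks C2 and releases the silyl cation, so the seven-membered ring contracts to the tetrahydrofuran and C7 emerges as the formyl group. The closest known reaction type is the Lewis acid-mediated 1,3 O-to-C (Petasis–Ferrier-type) rearrangement of 4,5-dihydro-1,3-dioxepines to 2,3-disubstituted tetrahydrofuran-3-carbaldehydes. The tetrahydrofuran closes in a 5-(enolexo)-endo-trig mode, endo with respect to the oxocarbenium C=O+, a mode that is open to oxocarbenium ions. The new tetrahydrofuran centre C3 is controlled by the dioxepine C5 centre, because allylic 1,3-strain with the Z-disposed silyloxy group holds H5 in the enol plane and the tethered electrophile then reaches the enol face anti to the bulky side chain (3,4-trans); the new centre C2 is set cis to the formyl group by the compact synclinal ion-pair transition state that is the kinetic preference of this rearrangement (2,3-cis). The step needs kinetic control, that is the aryl group anti to the side chain (2,4-trans) without re-ionization of the electron-rich benzylic ether, and this is secured by the ring-fixed Z enol geometry, the C5 substituent, −78 °C, the substoichiometric promoter and the hindered pyridine base; the acetal ionizes far faster than the benzylic silyl ether or the aryl benzyl ethers.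

Step 11
Reactants: 14 (2S,3R,4R)-tetrahydrofuran-3-carbaldehyde silyl ether
Product: 17 (1S,2S,5R,6S)-2-[4-(benzyloxy)-3-methoxyphenyl]-6-[4-(benzyloxy)-3-bromo-5-methoxyphenyl]-3,7-dioxabicyclo[3.3.0]octan-8-ol (both anomers; both aryl groups exo), via hydroxy aldehyde 15 (not isolated), via epimeric hydroxy aldehyde 16 (not isolated)
Conditions: TBAF, THF, 0 °C → rt
Reagents that add atoms: none
Why: Fluoride removes the silyl group and the basic medium epimerizes the aldehyde α-carbon through its enolate; only the 3,4-cis epimer 16 can close the five-membered hemiacetal, so the equilibrium should drain into the cis-fused lactol while C2, C4 and the carbinol centre stay untouched.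

Step 12
Reactants: 17 bicyclic lactol
Product: 18 (1R,2S,5R,6S)-2-[4-(benzyloxy)-3-methoxyphenyl]-6-[4-(benzyloxy)-3-bromo-5-methoxyphenyl]-3,7-dioxabicyclo[3.3.0]octane
Conditions: Et3SiH, BF3·OEt2, CH2Cl2, −78 → −40 °C
Reagents that add atoms: none
Why: Ionic hydrogenation of the lactol through the bicyclic oxocarbenium ion turns the hemiacetal carbon into CH2, creates no stereocentre and at low temperature should leave the two benzylic ether centres intact.

Step 13
Reactants: 18 bromo furofuran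
Product: 19 (1R,2S,5R,6S)-2-[4-(benzyloxy)-3-methoxyphenyl]-6-[4-(benzyloxy)-3-methoxy-5-(4,4,5,5-tetramethyl-1,3,2-dioxaborolan-2-yl)phenyl]-3,7-dioxabicyclo[3.3.0]octane
Conditions: B2pin2, Pd(dppf)Cl2 (5 mol%), KOAc, 1,4-dioxane, 90 °C
Reagents that add atoms: bis(pinacolato)diboron, CC1(C)OB(OC1(C)C)B1OC(C)(C)C(C)(C)O1
Why: Miyaura borylation of the aryl bromide proceeds under weakly basic conditions that the furofuran and the benzyl ethers tolerate.

Step 14
Reactants: 20 3-bromo-4,5-dihydroxybenzaldehyde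
Product: 21 3,4-bis(benzyloxy)-5-bromobenzaldehyde
Conditions: BnBr, K2CO3, DMF, 60 °C
Reagents that add atoms: benzyl bromide, BrCc1ccccc1
Why: Double Williamson etherification of the catechol protects both phenols before the base-mediated condensation.

Step 15
Reactants: 22 1-[2,4-bis(benzyloxy)-6-hydroxyphenyl]ethan-1-one
Product: 23 1-[2,4-bis(benzyloxy)-6-(methoxymethoxy)phenyl]ethan-1-one
Conditions: NaH, MOMCl, DMF, 0 °C → rt
Reagents that add atoms: chloromethyl methyl ether, COCCl
Why: Deprotonation breaks the hydrogen bond of the chelated phenol and alkylation gives the acid-labile methoxymethyl ether that is later removed selectively beside the benzyl ethers.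

Step 16
Reactants: 23 1-[2,4-bis(benzyloxy)-6-(methoxymethoxy)phenyl]ethan-1-one; 21 3,4-bis(benzyloxy)-5-bromobenzaldehyde
Product: 24 (E)-1-[2,4-bis(benzyloxy)-6-(methoxymethoxy)phenyl]-3-[3,4-bis(benzyloxy)-5-bromophenyl]prop-2-en-1-one
Conditions: KOH, EtOH/THF, rt
Reagents that add atoms: none
Why: Claisen–Schmidt condensation of the methyl ketone with the non-enolizable aldehyde should give the (E)-chalcone by aldol addition and E1cB dehydration.

Step 17
Reactants: 24 chalcone
Product: 25 [2,4-bis(benzyloxy)-6-(methoxymethoxy)phenyl][(2R,3S)-3-[3,4-bis(benzyloxy)-5-bromophenyl]oxiran-2-yl]methanone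
Conditions: poly-L-leucine, urea–H2O2, DBU, THF, rt
Reagents that add atoms: hydrogen peroxide (used as its urea adduct), OO
Why: Juliá–Colonna epoxidation, in which hydroperoxide adds to the enone held at the helical poly-L-leucine terminus so that one enone face is selected, should give the trans (2R,3S)-epoxide.

Step 18
Reactants: 25 chalcone epoxide
Product: 27 (2R,3R)-5,7-bis(benzyloxy)-2-[3,4-bis(benzyloxy)-5-bromophenyl]-3-hydroxychroman-4-one, via hydroxy epoxide 26 (not isolated)
Conditions: HCl (conc., cat.), MeOH/THF, 50 °C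
Reagents that add atoms: none
Why: Acid removes the methoxymethyl group and the freed phenol opens the protonated epoxide at the benzylic carbon with inversion (6-endo opening favoured by benzylic activation), so C3 keeps the epoxide configuration and the thermodynamically preferred 2,3-trans chromanone should result.

Step 19
Reactants: 19 lignan boronate; 27 (2R,3R)-bromo chromanone
Product: 28 (2R,3R)-5,7-bis(benzyloxy)-2-{3,4-bis(benzyloxy)-5-[2-(benzyloxy)-3-methoxy-5-{(1R,2S,5R,6S)-6-[4-(benzyloxy)-3-methoxyphenyl]-3,7-dioxabicyclo[3.3.0]octan-2-yl}phenyl]phenyl}-3-hydroxychroman-4-one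
Conditions: Pd(OAc)2 (5 mol%), SPhos (10 mol%), K3PO4, toluene/H2O, 60 °C
Reagents that add atoms: none
Why: Suzuki–Miyaura coupling with a bulky electron-rich biaryl phosphine joins two ortho-alkoxy aryl partners (only two ortho substituents on the new axis, so no stable atropisomers) under base mild enough for the 3-hydroxychromanone.

Step 20
Reactants: 28 hexa-O-benzyl ether of the target
Product: 29 CNP0226398.1
Conditions: H2 (1 atm), 10% Pd/C, EtOAc/MeOH, rt, stopped at complete debenzylation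
Reagents that add atoms: none
Why: Hydrogenolysis cleaves the six aryl benzyl ethers much faster than the dialkyl benzylic C–O bonds of the furofuran or the ketone, so the free hexaphenol should be obtained if the reaction is stopped once debenzylation is complete.

**Compound list**

1 | 3-bromo-4-hydroxy-5-methoxybenzaldehyde (5-bromovanillin) | O=Cc1cc(OC)c(O)c(Br)c1 | starting material
2 | 4-(benzyloxy)-3-bromo-5-methoxybenzaldehyde | O=Cc1cc(OC)c(OCc2ccccc2)c(Br)c1 | intermediate
3 | (S)-4-benzyloxazolidin-2-one | O=C1N[C@@H](Cc2ccccc2)CO1 | starting material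
4 | (S)-4-benzyl-3-[(E)-but-2-enoyl]oxazolidin-2-one | C/C=C/C(=O)N1[C@@H](Cc2ccccc2)COC1=O | intermediate
5 | (S)-4-benzyl-3-{(2S)-2-[(S)-[4-(benzyloxy)-3-bromo-5-methoxyphenyl](hydroxy)methyl]but-3-enoyl}oxazolidin-2-one | C=C[C@H](C(=O)N1[C@@H](Cc2ccccc2)COC1=O)[C@H](O)c1cc(OC)c(OCc2ccccc2)c(Br)c1 | intermediate
6 | (S)-4-benzyl-3-{(2S)-2-[(S)-[4-(benzyloxy)-3-bromo-5-methoxyphenyl][(tert-butyldimethylsilyl)oxy]methyl]but-3-enoyl}oxazolidin-2-one | C=C[C@H](C(=O)N1[C@@H](Cc2ccccc2)COC1=O)[C@H](O[Si](C)(C)C(C)(C)C)c1cc(OC)c(OCc2ccccc2)c(Br)c1 | intermediate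
7 | (2R)-2-{(S)-[4-(benzyloxy)-3-bromo-5-methoxyphenyl][(tert-butyldimethylsilyl)oxy]methyl}but-3-en-1-ol | C=C[C@H](CO)[C@H](O[Si](C)(C)C(C)(C)C)c1cc(OC)c(OCc2ccccc2)c(Br)c1 | intermediate
8 | 4-(benzyloxy)-3-methoxybenzaldehyde | O=Cc1ccc(OCc2ccccc2)c(OC)c1 | starting material
9 | 1-(benzyloxy)-4-[bis(2-bromoethoxy)methyl]-2-methoxybenzene | BrCCOC(OCCBr)c1ccc(OCc2ccccc2)c(OC)c1 | intermediate
10 | 1-(benzyloxy)-4-[(2-bromoethoxy)(chloro)methyl]-2-methoxybenzene (not isolated) | ClC(OCCBr)c1ccc(OCc2ccccc2)c(OC)c1 | intermediate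
11 | 1-(benzyloxy)-4-[(2-bromoethoxy){[(2R)-2-{(S)-[4-(benzyloxy)-3-bromo-5-methoxyphenyl][(tert-butyldimethylsilyl)oxy]methyl}but-3-en-1-yl]oxy}methyl]-2-methoxybenzene (both acetal epimers) | C=C[C@H](COC(OCCBr)c1ccc(OCc2ccccc2)c(OC)c1)[C@H](O[Si](C)(C)C(C)(C)C)c1cc(OC)c(OCc2ccccc2)c(Br)c1 | intermediate
12 | 1-(benzyloxy)-4-[(ethenyloxy){[(2R)-2-{(S)-[4-(benzyloxy)-3-bromo-5-methoxyphenyl][(tert-butyldimethylsilyl)oxy]methyl}but-3-en-1-yl]oxy}methyl]-2-methoxybenzene (both acetal epimers) | C=C[C@H](COC(OC=C)c1ccc(OCc2ccccc2)c(OC)c1)[C@H](O[Si](C)(C)C(C)(C)C)c1cc(OC)c(OCc2ccccc2)c(Br)c1 | intermediate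
13 | (5R)-2-[4-(benzyloxy)-3-methoxyphenyl]-5-{(S)-[4-(benzyloxy)-3-bromo-5-methoxyphenyl][(tert-butyldimethylsilyl)oxy]methyl}-4,5-dihydro-1,3-dioxepine (both C2 epimers) | C1=C[C@H](COC(c2ccc(OCc3ccccc3)c(OC)c2)O1)[C@H](O[Si](C)(C)C(C)(C)C)c1cc(OC)c(OCc2ccccc2)c(Br)c1 | intermediate
14 | (2S,3R,4R)-2-[4-(benzyloxy)-3-methoxyphenyl]-4-{(S)-[4-(benzyloxy)-3-bromo-5-methoxyphenyl][(tert-butyldimethylsilyl)oxy]methyl}tetrahydrofuran-3-carbaldehyde (2,3-cis, 3,4-trans) | O=C[C@H]1[C@@H](c2ccc(OCc3ccccc3)c(OC)c2)OC[C@@H]1[C@H](O[Si](C)(C)C(C)(C)C)c1cc(OC)c(OCc2ccccc2)c(Br)c1 | intermediate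
15 | (2S,3R,4R)-2-[4-(benzyloxy)-3-methoxyphenyl]-4-{(S)-[4-(benzyloxy)-3-bromo-5-methoxyphenyl](hydroxy)methyl}tetrahydrofuran-3-carbaldehyde (not isolated) | O=C[C@H]1[C@@H](c2ccc(OCc3ccccc3)c(OC)c2)OC[C@@H]1[C@H](O)c1cc(OC)c(OCc2ccccc2)c(Br)c1 | intermediate
16 | (2S,3S,4R)-2-[4-(benzyloxy)-3-methoxyphenyl]-4-{(S)-[4-(benzyloxy)-3-bromo-5-methoxyphenyl](hydroxy)methyl}tetrahydrofuran-3-carbaldehyde (2,3-trans, 3,4-cis; not isolated) | O=C[C@@H]1[C@@H](c2ccc(OCc3ccccc3)c(OC)c2)OC[C@@H]1[C@H](O)c1cc(OC)c(OCc2ccccc2)c(Br)c1 | intermediate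
17 | (1S,2S,5R,6S)-2-[4-(benzyloxy)-3-methoxyphenyl]-6-[4-(benzyloxy)-3-bromo-5-methoxyphenyl]-3,7-dioxabicyclo[3.3.0]octan-8-ol (both anomers) | COc1cc([C@H]2OC[C@H]3[C@@H]2C(O)O[C@@H]3c2cc(OC)c(OCc4ccccc4)c(Br)c2)ccc1OCc1ccccc1 | intermediate
18 | (1R,2S,5R,6S)-2-[4-(benzyloxy)-3-methoxyphenyl]-6-[4-(benzyloxy)-3-bromo-5-methoxyphenyl]-3,7-dioxabicyclo[3.3.0]octane | COc1cc([C@H]2OC[C@H]3[C@@H]2CO[C@@H]3c2cc(OC)c(OCc4ccccc4)c(Br)c2)ccc1OCc1ccccc1 | intermediate
19 | (1R,2S,5R,6S)-2-[4-(benzyloxy)-3-methoxyphenyl]-6-[4-(benzyloxy)-3-methoxy-5-(4,4,5,5-tetramethyl-1,3,2-dioxaborolan-2-yl)phenyl]-3,7-dioxabicyclo[3.3.0]octane | COc1cc([C@H]2OC[C@H]3[C@@H]2CO[C@@H]3c2cc(OC)c(OCc4ccccc4)c(B4OC(C)(C)C(C)(C)O4)c2)ccc1OCc1ccccc1 | intermediate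
20 | 3-bromo-4,5-dihydroxybenzaldehyde | O=Cc1cc(O)c(O)c(Br)c1 | starting material
21 | 3,4-bis(benzyloxy)-5-bromobenzaldehyde | O=Cc1cc(Br)c(OCc2ccccc2)c(OCc2ccccc2)c1 | intermediate
22 | 1-[2,4-bis(benzyloxy)-6-hydroxyphenyl]ethan-1-one | CC(=O)c1c(O)cc(OCc2ccccc2)cc1OCc1ccccc1 | starting material
23 | 1-[2,4-bis(benzyloxy)-6-(methoxymethoxy)phenyl]ethan-1-one | CC(=O)c1c(OCOC)cc(OCc2ccccc2)cc1OCc1ccccc1 | intermediate
24 | (E)-1-[2,4-bis(benzyloxy)-6-(methoxymethoxy)phenyl]-3-[3,4-bis(benzyloxy)-5-bromophenyl]prop-2-en-1-one | O=C(/C=C/c1cc(Br)c(OCc2ccccc2)c(OCc2ccccc2)c1)c1c(OCOC)cc(OCc2ccccc2)cc1OCc1ccccc1 | intermediate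
25 | [2,4-bis(benzyloxy)-6-(methoxymethoxy)phenyl][(2R,3S)-3-[3,4-bis(benzyloxy)-5-bromophenyl]oxiran-2-yl]methanone | O=C([C@@H]1O[C@H]1c1cc(Br)c(OCc2ccccc2)c(OCc2ccccc2)c1)c1c(OCOC)cc(OCc2ccccc2)cc1OCc1ccccc1 | intermediate
26 | [2,4-bis(benzyloxy)-6-hydroxyphenyl][(2R,3S)-3-[3,4-bis(benzyloxy)-5-bromophenyl]oxiran-2-yl]methanone (not isolated) | O=C([C@@H]1O[C@H]1c1cc(Br)c(OCc2ccccc2)c(OCc2ccccc2)c1)c1c(O)cc(OCc2ccccc2)cc1OCc1ccccc1 | intermediate
27 | (2R,3R)-5,7-bis(benzyloxy)-2-[3,4-bis(benzyloxy)-5-bromophenyl]-3-hydroxychroman-4-one | Brc1cc([C@H]2Oc3cc(OCc4ccccc4)cc(OCc4ccccc4)c3C(=O)[C@@H]2O)cc(OCc2ccccc2)c1OCc1ccccc1 | intermediate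
28 | (2R,3R)-5,7-bis(benzyloxy)-2-{3,4-bis(benzyloxy)-5-[2-(benzyloxy)-3-methoxy-5-{(1R,2S,5R,6S)-6-[4-(benzyloxy)-3-methoxyphenyl]-3,7-dioxabicyclo[3.3.0]octan-2-yl}phenyl]phenyl}-3-hydroxychroman-4-one | COc1cc([C@H]2OC[C@H]3[C@@H]2CO[C@@H]3c2cc(OC)c(OCc6ccccc6)c(-c3cc([C@H]4Oc5cc(OCc6ccccc6)cc(OCc6ccccc6)c5C(=O)[C@@H]4O)cc(OCc4ccccc4)c3OCc3ccccc3)c2)ccc1OCc1ccccc1 | intermediate
29 | CNP0226398.1, (2R,3R)-2-{3,4-dihydroxy-5-[2-hydroxy-5-{(1R,2S,5R,6S)-6-(4-hydroxy-3-methoxyphenyl)-3,7-dioxabicyclo[3.3.0]octan-2-yl}-3-methoxyphenyl]phenyl}-3,5,7-trihydroxychroman-4-one | COc1cc([C@H]2OC[C@H]3[C@@H]2CO[C@@H]3c2cc(OC)c(O)c(-c3cc([C@H]4Oc5cc(O)cc(O)c5C(=O)[C@@H]4O)cc(O)c3O)c2)ccc1O | target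

**Step count and risks**

Total step count: 20. Longest linear sequence: 13 steps (steps 1, 3, 4, 5, 7, 8, 9, 10, 11, 12, 13, 19, 20).

Steps most likely to fail:

1. Step 10 (ring contraction). The process at risk is loss of kinetic control. The electron-rich benzylic ether of the product can re-ionize and re-close, or the closure may not discriminate the two oxocarbenium faces. The aryl group would then end cis to the side chain and, after steps 11 and 12, sit endo on the bicycle. The fallback sets out from 13 and comes back at 18. The contraction is run whatever the ratio and the mixture is taken through steps 11 and 12. The C2-epimeric furofuran (1R,2R,5R,6S)-2-[4-(benzyloxy)-3-methoxyphenyl]-6-[4-(benzyloxy)-3-bromo-5-methoxyphenyl]-3,7-dioxabicyclo[3.3.0]octane F1 is separated from 18. It is equilibrated with BF3·OEt2 (0.2 equiv) in CH2Cl2 at 0 °C, the known acid-promoted epimerization of the benzylic centres of 2,6-diaryl-3,7-dioxabicyclo[3.3.0]octanes through reversible C2–O3 ionization. The bromine-free, more electron-rich aryl carbinol centre should ionize first. Compound 18 is removed by chromatography and F1 is recycled.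

2. Step 9 (ring-closing metathesis). The process at risk is catalyst deactivation by metathesis at the vinyl acetal end (a heteroatom-stabilized alkylidene) or acetal cleavage at the Lewis-acidic metal, so that the ring does not close. The fallback sets out from 2 and 9 and comes back at 13 without metathesis. 1,4-Bis[(tert-butyldimethylsilyl)oxy]but-2-yne is hydrozirconated with Cp2Zr(H)Cl and transmetalated with Me2Zn. The alkenylzinc is added to 2 in the presence of a chiral amino alcohol ligand, whose enantiomer is chosen to give the allylic alcohol (1R,2E)-1-[4-(benzyloxy)-3-bromo-5-methoxyphenyl]-4-[(tert-butyldimethylsilyl)oxy]-2-{[(tert-butyldimethylsilyl)oxy]methyl}but-2-en-1-ol F2. TBSOTf and 2,6-lutidine give the tris-silyl ether (1R,2E)-1-[4-(benzyloxy)-3-bromo-5-methoxyphenyl]-1,4-bis[(tert-butyldimethylsilyl)oxy]-2-{[(tert-butyldimethylsilyl)oxy]methyl}but-2-ene F3. HF·pyridine in THF at 0 °C removes the two primary silyl groups to give (2E)-2-{(R)-[4-(benzyloxy)-3-bromo-5-methoxyphenyl][(tert-butyldimethylsilyl)oxy]methyl}but-2-ene-1,4-diol F4, in which the two hydroxymethyl groups are cis. Transacetalization with 9 (PPTS, toluene, 60 °C) closes 2-[4-(benzyloxy)-3-methoxyphenyl]-5-{(R)-[4-(benzyloxy)-3-bromo-5-methoxyphenyl][(tert-butyldimethylsilyl)oxy]methyl}-4,7-dihydro-1,3-dioxepine F5. RuHCl(CO)(PPh3)3 (toluene, 80 °C) then moves the double bond into conjugation with the ring oxygen and gives 13. The carbinol centre is the same in space throughout; it is labelled R in F2 to F5 and S in 13 only because the ranking of its neighbours changes. In this variant the C5 configuration rests on substrate control in the hydride addition, and the C5 epimers would be separated.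

3. Step 19 (biaryl coupling). The process at risk is base-induced ring opening (retro-oxa-Michael) with C2/C3 epimerization of the 3-hydroxychromanone, together with protodeboronation of the ortho-alkoxy boronate during a slow coupling of two large partners. The fallback sets out from 19 and 21 and comes back at 28, with the coupling moved before the chromanone is built. Suzuki–Miyaura coupling of 19 with 21 (Pd(OAc)2, SPhos, K3PO4, toluene/H2O, 60 °C) gives the biaryl aldehyde 3,4-bis(benzyloxy)-5-[2-(benzyloxy)-3-methoxy-5-{(1R,2S,5R,6S)-6-[4-(benzyloxy)-3-methoxyphenyl]-3,7-dioxabicyclo[3.3.0]octan-2-yl}phenyl]benzaldehyde F6. Claisen–Schmidt condensation with 23 (KOH, EtOH/THF) gives the corresponding (E)-chalcone F7. Juliá–Colonna epoxidation (poly-L-leucine, urea–H2O2, DBU, THF) gives the (2R,3S)-epoxy ketone F8. HCl in MeOH/THF at 40 °C removes the methoxymethyl group and closes the chromanone to 28.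

Further compounds
F1 | step 10 | (1R,2R,5R,6S)-2-[4-(benzyloxy)-3-methoxyphenyl]-6-[4-(benzyloxy)-3-bromo-5-methoxyphenyl]-3,7-dioxabicyclo[3.3.0]octane | COc1cc([C@@H]2OC[C@H]3[C@@H]2CO[C@@H]3c2cc(OC)c(OCc4ccccc4)c(Br)c2)ccc1OCc1ccccc1
F2 | step 9 | (1R,2E)-1-[4-(benzyloxy)-3-bromo-5-methoxyphenyl]-4-[(tert-butyldimethylsilyl)oxy]-2-{[(tert-butyldimethylsilyl)oxy]methyl}but-2-en-1-ol | O[C@H](c1cc(OC)c(OCc2ccccc2)c(Br)c1)/C(CO[Si](C)(C)C(C)(C)C)=C/CO[Si](C)(C)C(C)(C)C
F3 | step 9 | (1R,2E)-1-[4-(benzyloxy)-3-bromo-5-methoxyphenyl]-1,4-bis[(tert-butyldimethylsilyl)oxy]-2-{[(tert-butyldimethylsilyl)oxy]methyl}but-2-ene | CC(C)(C)[Si](C)(C)O[C@H](c1cc(OC)c(OCc2ccccc2)c(Br)c1)/C(CO[Si](C)(C)C(C)(C)C)=C/CO[Si](C)(C)C(C)(C)C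
F4 | step 9 | (2E)-2-{(R)-[4-(benzyloxy)-3-bromo-5-methoxyphenyl][(tert-butyldimethylsilyl)oxy]methyl}but-2-ene-1,4-diol | CC(C)(C)[Si](C)(C)O[C@H](c1cc(OC)c(OCc2ccccc2)c(Br)c1)/C(CO)=C/CO
F5 | step 9 | 2-[4-(benzyloxy)-3-methoxyphenyl]-5-{(R)-[4-(benzyloxy)-3-bromo-5-methoxyphenyl][(tert-butyldimethylsilyl)oxy]methyl}-4,7-dihydro-1,3-dioxepine | CC(C)(C)[Si](C)(C)O[C@H](c1cc(OC)c(OCc2ccccc2)c(Br)c1)C1=CCOC(c2ccc(OCc3ccccc3)c(OC)c2)OC1
F6 | step 19 | 3,4-bis(benzyloxy)-5-[2-(benzyloxy)-3-methoxy-5-{(1R,2S,5R,6S)-6-[4-(benzyloxy)-3-methoxyphenyl]-3,7-dioxabicyclo[3.3.0]octan-2-yl}phenyl]benzaldehyde | COc1cc([C@H]2OC[C@H]3[C@@H]2CO[C@@H]3c2cc(OC)c(OCc4ccccc4)c(-c3cc(C=O)cc(OCc4ccccc4)c3OCc3ccccc3)c2)ccc1OCc1ccccc1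
F7 | step 19 | (E)-1-[2,4-bis(benzyloxy)-6-(methoxymethoxy)phenyl]-3-{3,4-bis(benzyloxy)-5-[2-(benzyloxy)-3-methoxy-5-{(1R,2S,5R,6S)-6-[4-(benzyloxy)-3-methoxyphenyl]-3,7-dioxabicyclo[3.3.0]octan-2-yl}phenyl]phenyl}prop-2-en-1-one | COc1cc([C@H]2OC[C@H]3[C@@H]2CO[C@@H]3c2cc(OC)c(OCc4ccccc4)c(-c3cc(/C=C/C(=O)c4c(OCOC)cc(OCc5ccccc5)cc4OCc4ccccc4)cc(OCc4ccccc4)c3OCc3ccccc3)c2)ccc1OCc1ccccc1
F8 | step 19 | [2,4-bis(benzyloxy)-6-(methoxymethoxy)phenyl][(2R,3S)-3-{3,4-bis(benzyloxy)-5-[2-(benzyloxy)-3-methoxy-5-{(1R,2S,5R,6S)-6-[4-(benzyloxy)-3-methoxyphenyl]-3,7-dioxabicyclo[3.3.0]octan-2-yl}phenyl]phenyl}oxiran-2-yl]methanone | COc1cc([C@H]2OC[C@H]3[C@@H]2CO[C@@H]3c2cc(OC)c(OCc4ccccc4)c(-c3cc([C@@H]4O[C@H]4C(=O)c4c(OCOC)cc(OCc5ccccc5)cc4OCc4ccccc4)cc(OCc4ccccc4)c3OCc3ccccc3)c2)ccc1OCc1ccccc1
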